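**Two ratios.** G stands to X at 5.00 to one in the winter run and at 0.625 to one in the summer run. X is therefore the limiting reagent in winter, and G is in summer. I balance each flask on that reagent.

| setting | spring | dusk | noon | winter | summer |
|---|---|---|---|---|---|
| X | 0.120 M | 0.0480 M | 0.180 M | 0.120 M | 0.240 M |
| G | 0.300 M | 0.228 M | 0.300 M | 0.600 M | 0.150 M |
| time |  |  |  |  | 61 min |

- spring run (time / min: [J] / M): 2.4: 0.0056; 3.9: 0.0098; 6.1: 0.0134; 9.7: 0.0200; 15: 0.0278; 24: 0.0389; 39: 0.0508; 61: 0.0567
- dusk run (time / min: [J] / M): 2.4: 0.0013; 3.9: 0.0025; 6.1: 0.0037; 9.7: 0.0068; 15: 0.0095; 24: 0.0129; 39: 0.0172; 61: 0.0208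
- noon run (time / min: [J] / M): 2.4: 0.0088; 3.9: 0.0130; 6.1: 0.0187; 9.7: 0.0290; 15: 0.0406; 24: 0.0559; 39: 0.0700; 61: 0.0804
- winter run (time / min: [J] / M): 2.4: 0.0107; 3.9: 0.0174; 6.1: 0.0243; 9.7: 0.0365; 15: 0.0500; 24: 0.0644; 39: 0.0753; 61: 0.0746

(readings scatter by 6 × 10⁻⁴ M)

- Overall: X + G -> J.
- Constant volume, constant temperature.
- What is held in complexes is read along with the free species.
- "The second partner" is G.
- An order is taken over about fifteen percent of the charge, up and down.

* reaction order in [G] at the outset, round the charge of the spring run, defined at two percent of the X turned into J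
* reaction order in [X] at the outset, round the charge of the spring run, defined at two percent of the X turned into J (one fixed amount of J, the same in the runs compared)
* J in the summer run at 61 min, as a share of the X charged

**The stall.** The winter run reads 0.0753 M of J at 39 min and 0.0746 M at 61 min, a flat stretch within the scatter. Yet 0.0454 M of its X charge is not in J, and G is in excess. Taken at face value, winter stops with both reagents still there.

**Rate law.** Let x be the amount of X turned so far, whether or not it is still J, and take dx/dt = k[X][G]. The spring reading at 9.7 min, integrated, gives k = 0.0649 L mol⁻¹ min⁻¹. Winter gives 0.0644 L mol⁻¹ min⁻¹ and noon 0.0636 L mol⁻¹ min⁻¹, so I take both orders as one.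

**Kept share.** With this k, the law puts x in the winter run at 0.105 M by 61 min, more than the J read. I read the gap as J that has gone on to something else, not as a stop. J over x in winter there reads 0.709; I call this ratio the kept share φ. Spring, with other charges, reads 0.745.

**Summer estimate.** The law gives x = 0.0800 M at 61 min, below the G charge. Multiplied by φ, that is 0.0567 M of J, or 23.6% of the X charged.

The forecast gives 0.95 in G, 0.97 in X and 24%, holding that “A first-order loss of J, k₂ ≈ 0.009 per min, reproduces all four values at 61 min”.

**The result.** The summer run holds 22.2% of its X charge as J at 61 min, which is 0.0532 M, and the orders at the outset, round the spring charge, are 1.1 in G and 0.95 in X.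

    2 G ⇌ G2, settled at all times (45.20 L mol⁻¹)
    X + G2 → J + G (0.2208 L mol⁻¹ min⁻¹)
    J → Ja (0.009060 min⁻¹)
    X + G ⇌ XG, settled at all times (4.660 L mol⁻¹)

The fit with the main steps alone forecasts 26.4% for the summer run. Divided by φ at its winter reading, the summer J stands for an estimated x = 0.0750 M. That estimate leaves 0.0750 M of the 0.150 M of G charged unturned in summer, bound forms counted.

(The numbers in the tables come from a simulation on assumed constants, and the scatter is random.)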